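**Plan**

1. Numbering: bicyclo[3.2.1]oct-3-ene-2,8-dione C1–C8 (C5 quaternary bridgehead, C8 bridging ketone, aryl-bearing C6 next to C5 and C7 next to C1); fused cyclopentane C4–C5–C9–C10–C11; indane methine C12; ring B is the resorcinol on C10.
2. Enabling feature: the enone carbons C2–C3–C4 lie between the two α-carbons (C1 and C5) of the C8 cyclopentanone and have the oxidation level of a propiolate. Cutting C5–C4 and C1–C2 therefore opens the cyclohexenone and the cyclopentane to a cyclopentanone with a phenyl alkynoate chain on C5.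
3. Further cuts: C11–C12 and C12–ring B (4-methoxybenzaldehyde supplies C12); C5–C9 (benzylic cation plus silyl enol ether); C6–aryl and C7–aryl (two conjugate arylations); C9–aryl and C10–C11 (Grignard addition to a Weinreb amide, Evans propargylation).
4. Forward order: cyclopentanone from a silyloxycyclopentenone, side chain joined at C5, cyclopentane (C5–C4) and cyclohexenone (C1–C2) closed in one anionic cascade, indane closed by aldehyde annulation, global demethylation.
5. Stereochemistry: C7 from (S)-4-silyloxycyclopentenone (anti cuprate addition, then elimination); C6 anti to C7; C10 from the (S)-benzyl oxazolidinone; C9 by 1,2-induction from C10 in the SN1 step; C5 anti to the C6 aryl and C1 by the tether in the cascade; C11 by the obligatory cis indane fusion and C12 by exo (trans to C4) Friedel–Crafts closure.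

Key step: step 11

Remark: the two arylmagnesium bromides and (S)-4-(tert-butyldimethylsilyloxy)cyclopent-2-en-1-one are taken as purchased; from compound 18 onward the atoms carry the core numbering of the plan.

**Route**

Step 1
Reactants: 1 (4S)-4-[(tert-butyldimethylsilyl)oxy]cyclopent-2-en-1-one; 2 (3,5-dimethoxyphenyl)magnesium bromide
Product: 4 (3R,4S)-4-[(tert-butyldimethylsilyl)oxy]-3-(3,5-dimethoxyphenyl)cyclopentan-1-one, via trimethylsilyl enol ether 3 (not isolated)
Conditions: 2, CuBr·SMe2 (10 mol%), Me3SiCl, THF, −78 °C; then 1 M HCl, 0 °C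
Reagents that add atoms: none
Why: Copper-catalysed, Me3SiCl-accelerated conjugate addition of the aryl Grignard reagent occurs anti to the C4 silyloxy group and gives the 3,4-trans ketone once the transient enol ether is hydrolysed in the cold acidic work-up, which the TBS ether survives.

Step 2
Reactants: 4 (3R,4S)-4-[(tert-butyldimethylsilyl)oxy]-3-(3,5-dimethoxyphenyl)cyclopentan-1-one
Product: 5 (4S)-4-(3,5-dimethoxyphenyl)cyclopent-2-en-1-one
Conditions: DBU, CH2Cl2, 0 °C
Reagents that add atoms: none
Why: E1cB elimination of the β-silyloxy group gives the enone without touching the aryl-bearing stereocentre, which a cold and short exposure to the base should preserve.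

Step 3
Reactants: 5 (4S)-4-(3,5-dimethoxyphenyl)cyclopent-2-en-1-one; 6 (4-methoxyphenyl)magnesium bromide
Product: 7 {[(3R,4S)-4-(3,5-dimethoxyphenyl)-3-(4-methoxyphenyl)cyclopent-1-en-1-yl]oxy}trimethylsilane
Conditions: 6, CuBr·SMe2 (10 mol%), Me3SiCl, THF, −78 °C; Et3N, pentane, cold aq. NaHCO3
Reagents that add atoms: chlorotrimethylsilane, C[Si](C)(C)Cl
Why: The second copper-catalysed conjugate addition takes place anti to the C4 aryl group (3,4-trans), and silylation in situ fixes the enolate regiospecifically on the carbon next to the new aryl group, the future C5.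

Step 4
Reactants: 8 (3,5-dimethoxyphenyl)acetic acid; 9 (4S)-4-benzyl-1,3-oxazolidin-2-one
Product: 11 (4S)-4-benzyl-3-[(3,5-dimethoxyphenyl)acetyl]-1,3-oxazolidin-2-one, via mixed pivalic anhydride 10 (not isolated)
Conditions: t-BuCOCl, Et3N, THF, −20 °C; then 9, LiCl, 20 °C
Reagents that add atoms: none
Why: N-Acylation of the oxazolidinone through the mixed anhydride under LiCl/Et3N activation is a standard entry to Evans imides and creates no stereocentre.

Step 5
Reactants: 11 (4S)-4-benzyl-3-[(3,5-dimethoxyphenyl)acetyl]-1,3-oxazolidin-2-one; 12 3-bromoprop-1-yne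
Product: 13 (4S)-4-benzyl-3-[(2S)-2-(3,5-dimethoxyphenyl)pent-4-ynoyl]-1,3-oxazolidin-2-one
Conditions: NaN(SiMe3)2, THF, −78 °C; then 12, −78 → −40 °C
Reagents that add atoms: none
Why: Evans alkylation, in which the chelated Z sodium enolate is propargylated on the face opposite the benzyl group, which sets the future C10 as S.

Step 6
Reactants: 13 (4S)-4-benzyl-3-[(2S)-2-(3,5-dimethoxyphenyl)pent-4-ynoyl]-1,3-oxazolidin-2-one
Product: 14 (2S)-2-(3,5-dimethoxyphenyl)-N-methoxy-N-methylpent-4-ynamide
Conditions: MeNH(OMe)·HCl, AlMe3, CH2Cl2, 0 → 20 °C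
Reagents that add atoms: N,O-dimethylhydroxylamine hydrochloride, CNOC.Cl
Why: Transamination with the aluminium amide (Weinreb amide formation) cleaves the auxiliary at the exocyclic carbonyl under non-basic conditions that should leave the α-aryl stereocentre intact.

Step 7
Reactants: 14 (2S)-2-(3,5-dimethoxyphenyl)-N-methoxy-N-methylpent-4-ynamide; 6 (4-methoxyphenyl)magnesium bromide
Product: 15 (2S)-2-(3,5-dimethoxyphenyl)-1-(4-methoxyphenyl)pent-4-yn-1-one
Conditions: 6 (3 equiv), THF, 0 °C; cold aq. NH4Cl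
Reagents that add atoms: none
Why: Grignard addition to a Weinreb amide stops at the chelated tetrahedral adduct, so the enolisable α-aryl ketone is released only on the cold quench, one equivalent of reagent being spent on the alkyne C–H.

Step 8
Reactants: 15 (2S)-2-(3,5-dimethoxyphenyl)-1-(4-methoxyphenyl)pent-4-yn-1-one
Product: 16 (2S)-2-(3,5-dimethoxyphenyl)-1-(4-methoxyphenyl)pent-4-yn-1-ol (both C1 epimers)
Conditions: NaBH4, CeCl3·7H2O, MeOH, −20 °C
Reagents that add atoms: none
Why: Luche reduction is fast and only weakly basic, so C10 should not epimerise, and the mixture at the carbinol carbon is harmless because that centre is ionised in step 10.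

Step 9
Reactants: 16 (2S)-2-(3,5-dimethoxyphenyl)-1-(4-methoxyphenyl)pent-4-yn-1-ol
Product: 17 phenyl (5S)-5-(3,5-dimethoxyphenyl)-6-(4-methoxyphenyl)-6-[(phenoxycarbonyl)oxy]hex-2-ynoate (both C6 epimers)
Conditions: n-BuLi (2.1 equiv), THF, −78 °C; then ClCO2Ph (2.4 equiv), −78 → −20 °C
Reagents that add atoms: phenyl chloroformate, O=C(Cl)Oc1ccccc1
Why: Double deprotonation and acylation of both the alkoxide and the lithium acetylide with the chloroformate installs the phenyl alkynoate and at the same time turns the benzylic oxygen into a carbonate leaving group.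

Step 10
Reactants: 7 {[(3R,4S)-4-(3,5-dimethoxyphenyl)-3-(4-methoxyphenyl)cyclopent-1-en-1-yl]oxy}trimethylsilane; 17 phenyl (5S)-5-(3,5-dimethoxyphenyl)-6-(4-methoxyphenyl)-6-[(phenoxycarbonyl)oxy]hex-2-ynoate
Product: 18 phenyl (5R,6S)-5-(3,5-dimethoxyphenyl)-6-[(1S,2R,3S)-3-(3,5-dimethoxyphenyl)-2-(4-methoxyphenyl)-5-oxocyclopentyl]-6-(4-methoxyphenyl)hex-2-ynoate
Conditions: Me3SiOTf (10 mol%), CH2Cl2, −78 → −40 °C; aq. NaHCO3
Reagents that add atoms: none
Why: SN1 benzylation of a silyl enol ether (Mukaiyama-type alkylation) in which the p-methoxybenzylic cation, held with H-10 in the aryl plane by allylic 1,3-strain, is attacked on the face anti to the 3,5-dimethoxyphenyl group to set C9, while the enol ether reacts anti to its neighbouring aryl group and the electron-poor alkynoate stays inert.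

Step 11
Reactants: 18 phenyl (5R,6S)-5-(3,5-dimethoxyphenyl)-6-[(1S,2R,3S)-3-(3,5-dimethoxyphenyl)-2-(4-methoxyphenyl)-5-oxocyclopentyl]-6-(4-methoxyphenyl)hex-2-ynoate
Product: 20 tricyclic enedione (1S,5R,6S,7R,9R,10R)-7,10-bis(3,5-dimethoxyphenyl)-6,9-bis(4-methoxyphenyl)-4,5-cyclopenta-fused bicyclo[3.2.1]oct-3-ene-2,8-dione, via spiro alkylidene ester 19 (not isolated)
Conditions: LiN(SiMe3)2 (0.3 equiv), THF (0.01 M), −78 → 0 °C; then LiN(SiMe3)2 (2.2 equiv), 0 → 20 °C; AcOH
Reagents that add atoms: none
Why: With a substoichiometric first charge of base the ketone enolates equilibrate through free ketone, and only the more substituted C5 enolate can reach the alkynoate, adding to C4 in a 5-exo-dig Michael reaction that closes the cyclopentane and leaves the spiro alkylidene ester 19 after proton transfer (base-catalysed carbocyclisation of a ketone onto a tethered ynoate). The second charge of base forms the C1 enolate, the only one left to the now quaternary ketone, which attacks the phenyl ester in a 6-exo-trig Claisen (Dieckmann-type) C-acylation that closes the cyclohexenone and hence the bicyclo[3.2.1]octene. C5 is set by approach of the tethered alkyne to the enolate face anti to the adjacent C6 aryl group, and C1 follows from the tether because C2 can only reach the face on which C4 already sits. Alkene geometry in 19 should not be limiting: protonation of the allenolate from the less hindered C11 side gives the reactive Z ester, and γ-deprotonation at C11 gives a dienolate (or, after loss of phenoxide, a vinylketene) with a freely rotating C3–C4 bond. O-Acylation to the enol lactone is reversible with lithium phenoxide, whereas the C-acylated diketone cannot enolise at its bridgeheads, is not reopened by the poorly nucleophilic phenoxide and is drained as its C11 dienolate by the excess base. The acidic quench should return the conjugated enone, and any β,γ-isomer from α-protonation converges in step 12.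

Step 12
Reactants: 20 tricyclic enedione
Product: 21 C2 tert-butyldimethylsilyl dienol ether of 20 (C2=C3 and C4=C11)
Conditions: t-BuMe2SiOTf, Et3N, CH2Cl2, 0 °C
Reagents that add atoms: tert-butyldimethylsilyl trifluoromethanesulfonate, CC(C)(C)[Si](C)(C)OS(=O)(=O)C(F)(F)F
Why: Soft enolisation can only remove H-11 because C1 is a bridgehead and C5 is quaternary, so the extended silyl dienol ether should form as a single regioisomer.

Step 13
Reactants: 21 C2 tert-butyldimethylsilyl dienol ether of 20; 22 4-methoxybenzaldehyde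
Product: 24 heptamethyl ether of the target (1S,5S,6S,7R,9R,10R,11R,12R), via carbinol adduct 23 (not isolated)
Conditions: 22, BF3·OEt2, CH2Cl2, −78 → 20 °C; aq. NaHCO3
Reagents that add atoms: none
Why: Vinylogous Mukaiyama aldol addition at C11 is followed by ionisation of the benzylic oxygen and intramolecular Friedel–Crafts alkylation of ring B at C2' (ortho and para to its methoxy groups), the indane being able to close only cis-fused, which fixes C11, with the C12 aryl group taking the exo position trans to C4; an adduct formed on the wrong face of C11 can re-enter by loss of H-11 to the arylidene dienone and re-closure.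

Step 14
Reactants: 24 heptamethyl ether of the target
Product: 25 target heptaphenol (CNP0407321.1)
Conditions: BBr3, CH2Cl2, −78 → 20 °C; then MeOH, H2O
Reagents that add atoms: none
Why: Lewis-acid cleavage of the seven aryl methyl ethers with a non-basic quench, so that the non-enolisable bridged β-diketone is not opened by retro-Claisen attack and no stereocentre is touched.

**Compound list**

1 | (4S)-4-[(tert-butyldimethylsilyl)oxy]cyclopent-2-en-1-one | O=C1C=C[C@@H](O[Si](C)(C)C(C)(C)C)C1 | starting material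
2 | (3,5-dimethoxyphenyl)magnesium bromide | COc1cc(OC)cc([Mg]Br)c1 | starting material
3 | trimethylsilyl enol ether of 4 (1,2-trans aryl and silyloxy groups) | C[Si](C)(C)OC1=C[C@H](c2cc(OC)cc(OC)c2)[C@@H](O[Si](C)(C)C(C)(C)C)C1 | intermediate
4 | (3R,4S)-4-[(tert-butyldimethylsilyl)oxy]-3-(3,5-dimethoxyphenyl)cyclopentan-1-one | O=C1C[C@H](c2cc(OC)cc(OC)c2)[C@@H](O[Si](C)(C)C(C)(C)C)C1 | intermediate
5 | (4S)-4-(3,5-dimethoxyphenyl)cyclopent-2-en-1-one | O=C1C[C@H](c2cc(OC)cc(OC)c2)C=C1 | intermediate
6 | (4-methoxyphenyl)magnesium bromide | COc1ccc([Mg]Br)cc1 | starting material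
7 | {[(3R,4S)-4-(3,5-dimethoxyphenyl)-3-(4-methoxyphenyl)cyclopent-1-en-1-yl]oxy}trimethylsilane | C[Si](C)(C)OC1=C[C@H](c2ccc(OC)cc2)[C@@H](c2cc(OC)cc(OC)c2)C1 | intermediate
8 | (3,5-dimethoxyphenyl)acetic acid | COc1cc(CC(=O)O)cc(OC)c1 | starting material
9 | (4S)-4-benzyl-1,3-oxazolidin-2-one | O=C1OC[C@H](Cc2ccccc2)N1 | starting material
10 | (3,5-dimethoxyphenyl)acetic pivalic anhydride | COc1cc(CC(=O)OC(=O)C(C)(C)C)cc(OC)c1 | intermediate
11 | (4S)-4-benzyl-3-[(3,5-dimethoxyphenyl)acetyl]-1,3-oxazolidin-2-one | O=C1OC[C@H](Cc2ccccc2)N1C(=O)Cc1cc(OC)cc(OC)c1 | intermediate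
12 | 3-bromoprop-1-yne (propargyl bromide) | C#CCBr | starting material
13 | (4S)-4-benzyl-3-[(2S)-2-(3,5-dimethoxyphenyl)pent-4-ynoyl]-1,3-oxazolidin-2-one | O=C1OC[C@H](Cc2ccccc2)N1C(=O)[C@@H](CC#C)c1cc(OC)cc(OC)c1 | intermediate
14 | (2S)-2-(3,5-dimethoxyphenyl)-N-methoxy-N-methylpent-4-ynamide | CON(C)C(=O)[C@@H](CC#C)c1cc(OC)cc(OC)c1 | intermediate
15 | (2S)-2-(3,5-dimethoxyphenyl)-1-(4-methoxyphenyl)pent-4-yn-1-one | COc1ccc(cc1)C(=O)[C@@H](CC#C)c1cc(OC)cc(OC)c1 | intermediate
16 | (2S)-2-(3,5-dimethoxyphenyl)-1-(4-methoxyphenyl)pent-4-yn-1-ol, both C1 epimers | COc1ccc(cc1)C(O)[C@@H](CC#C)c1cc(OC)cc(OC)c1 | intermediate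
17 | phenyl (5S)-5-(3,5-dimethoxyphenyl)-6-(4-methoxyphenyl)-6-[(phenoxycarbonyl)oxy]hex-2-ynoate, both C6 epimers | COc1ccc(cc1)C(OC(=O)Oc1ccccc1)[C@@H](CC#CC(=O)Oc1ccccc1)c1cc(OC)cc(OC)c1 | intermediate
18 | phenyl (5R,6S)-5-(3,5-dimethoxyphenyl)-6-[(1S,2R,3S)-3-(3,5-dimethoxyphenyl)-2-(4-methoxyphenyl)-5-oxocyclopentyl]-6-(4-methoxyphenyl)hex-2-ynoate | O=C(Oc1ccccc1)C#CC[C@@H](c1cc(OC)cc(OC)c1)[C@H](c1ccc(OC)cc1)[C@@H]1C(=O)C[C@H](c2cc(OC)cc(OC)c2)[C@H]1c1ccc(OC)cc1 | intermediate
19 | phenyl (2Z)-[3,8-bis(3,5-dimethoxyphenyl)-4,9-bis(4-methoxyphenyl)-6-oxospiro[4.4]nonan-1-ylidene]acetate, configured as in 20 | O=C(Oc1ccccc1)/C=C1/C[C@@H](c2cc(OC)cc(OC)c2)[C@H](c2ccc(OC)cc2)[C@]12C(=O)C[C@H](c1cc(OC)cc(OC)c1)[C@H]2c1ccc(OC)cc1 | intermediate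
20 | tricyclic enedione, core numbering (1S,5R,6S,7R,9R,10R): 7,10-bis(3,5-dimethoxyphenyl)-6,9-bis(4-methoxyphenyl) derivative of the C4–C5 cyclopenta-fused bicyclo[3.2.1]oct-3-ene-2,8-dione (skeleton tricyclo[6.2.1.0(1,5)]undec-5-ene-7,11-dione) | O=C1C=C2C[C@@H](c3cc(OC)cc(OC)c3)[C@H](c3ccc(OC)cc3)[C@]23C(=O)[C@H]1[C@H](c1cc(OC)cc(OC)c1)[C@H]3c1ccc(OC)cc1 | intermediate
21 | C2 tert-butyldimethylsilyl dienol ether of 20 (C2=C3, C4=C11; C8 ketone retained) | CC(C)(C)[Si](C)(C)OC1=CC2=C[C@@H](c3cc(OC)cc(OC)c3)[C@H](c3ccc(OC)cc3)[C@]23C(=O)[C@H]1[C@H](c1cc(OC)cc(OC)c1)[C@H]3c1ccc(OC)cc1 | intermediate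
22 | 4-methoxybenzaldehyde | COc1ccc(C=O)cc1 | starting material
23 | 11-[hydroxy(4-methoxyphenyl)methyl] derivative of 20 (drawn as the carbinol, present as its boron alkoxide; C11 and C12 epimers) | O=C1C=C2C(C(O)c4ccc(OC)cc4)[C@@H](c3cc(OC)cc(OC)c3)[C@H](c3ccc(OC)cc3)[C@]23C(=O)[C@H]1[C@H](c1cc(OC)cc(OC)c1)[C@H]3c1ccc(OC)cc1 | intermediate
24 | heptamethyl ether of the target, core numbering (1S,5S,6S,7R,9R,10R,11R,12R) | O=C1C=C2[C@H]3[C@H](c4ccc(OC)cc4)c4c(OC)cc(OC)cc4[C@H]3[C@H](c3ccc(OC)cc3)[C@]23C(=O)[C@H]1[C@H](c1cc(OC)cc(OC)c1)[C@H]3c1ccc(OC)cc1 | intermediate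
25 | target heptaphenol CNP0407321.1, core numbering (1S,5S,6S,7R,9R,10R,11R,12R) | O=C1C=C2[C@H]3[C@H](c4ccc(O)cc4)c4c(O)cc(O)cc4[C@H]3[C@H](c3ccc(O)cc3)[C@]23C(=O)[C@H]1[C@H](c1cc(O)cc(O)c1)[C@H]3c1ccc(O)cc1 | target

**Count and risks**

Total steps: 14. Longest linear sequence: 11 steps (8 to 25 through steps 4–14); silyl enol ether 7 is made in parallel in 3 steps.

Step 13. The first C–C bond at C11 may form on the face anti to ring B. Such an adduct cannot cyclise and would instead lose H-11 to the arylidene dienone or alkylate other arenes intermolecularly. The fallback sets out from 21 and returns at 24; it brings in the one-carbon unit as an acetal and the aryl group last. Reaction of 21 with HC(OMe)3 and BF3·OEt2 (CH2Cl2, −78 °C) would give the 11-(dimethoxymethyl) enedione F1. Treatment of this with CF3SO3H in CH2Cl2 containing excess anisole would ionise the acetal. The oxocarbenium ion can equilibrate C11 through its enol ether until the cis epimer is trapped by ring B (Bradsher-type cyclisation). The indanyl methyl ether so formed would ionise again to a C12 cation, which anisole should capture at its para position from the convex face, trans to C4, to give 24.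

Step 10. Face discrimination at the C9 cation may be weak (aryl against propargyl on C10), and loss of H-10 from the cation to a stilbene would erase C10. The fallback sets out from 14 and 7 and returns at 18; C9 enters as an aldehyde carbon and its aryl group is added afterwards under control of the ring. Reduction of 14 with i-Bu2AlH (THF, −78 °C) would give (2S)-2-(3,5-dimethoxyphenyl)pent-4-ynal F2, used at once in a BF3·OEt2-mediated Mukaiyama aldol addition with 7 to give the β-hydroxy ketone F3. Dehydration (MsCl, Et3N, then DBU, 0 °C) would give the (E)-alkylidene cyclopentanone F4. Copper-mediated conjugate addition of 6 (CuBr·SMe2, THF, −40 °C) should deliver the anisyl group to C9 from the face anti to the C6 aryl group, which allylic strain holds pseudo-axial over the exocyclic alkene. This gives the alkynyl ketone F5 with the C9 configuration of 18, although the C10 stereocentre may oppose the ring here. Coupling of the terminal alkyne with ClCO2Ph (PdCl2(PPh3)2, CuI, Et3N) would then return 18.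

Step 11. The cascade may stop after the Michael addition, with O-acylation of the C1 enolate to the enol lactone or intermolecular acyl transfer in place of closure of the strained bridged β-diketone. The fallback sets out from 18 and returns at 20; it makes the C1–C2 bond by an aldol addition at the aldehyde oxidation level. The Michael stage alone (LiN(SiMe3)2, 0.3 equiv, THF, 0 °C) would be used to isolate 19. i-Bu2AlH would reduce both the phenyl ester and the ketone to the allylic alcohol–cyclopentanol diol F6, and Dess–Martin periodinane would give the (Z)-keto enal F7. LiN(SiMe3)2 at −78 °C would form the only possible (C1) enolate, which adds to the aldehyde to give the bridged allylic ketol F8. A second Dess–Martin oxidation would return 20.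

**Further compounds**

F1 | step 13 | 11-(dimethoxymethyl) derivative of enedione 20 (C11 epimers) | O=C1C=C2C(C(OC)OC)[C@@H](c3cc(OC)cc(OC)c3)[C@H](c3ccc(OC)cc3)[C@]23C(=O)[C@H]1[C@H](c1cc(OC)cc(OC)c1)[C@H]3c1ccc(OC)cc1
F2 | step 10 | (2S)-2-(3,5-dimethoxyphenyl)pent-4-ynal | O=C[C@@H](CC#C)c1cc(OC)cc(OC)c1
F3 | step 10 | 2-[(2S)-2-(3,5-dimethoxyphenyl)-1-hydroxypent-4-yn-1-yl]-4-(3,5-dimethoxyphenyl)-3-(4-methoxyphenyl)cyclopentan-1-one, ring configured as in 18, carbinol epimers | OC([C@@H](CC#C)c1cc(OC)cc(OC)c1)[C@@H]1C(=O)C[C@H](c2cc(OC)cc(OC)c2)[C@H]1c1ccc(OC)cc1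
F4 | step 10 | (E)-2-[2-(3,5-dimethoxyphenyl)pent-4-yn-1-ylidene]-4-(3,5-dimethoxyphenyl)-3-(4-methoxyphenyl)cyclopentan-1-one, stereocentres as in F3 | O=C1C[C@H](c2cc(OC)cc(OC)c2)[C@@H](c2ccc(OC)cc2)/C1=C\[C@@H](CC#C)c1cc(OC)cc(OC)c1
F5 | step 10 | terminal alkyne analogue of 18 (alkynoate replaced by C≡C–H) | C#CC[C@@H](c1cc(OC)cc(OC)c1)[C@H](c1ccc(OC)cc1)[C@@H]1C(=O)C[C@H](c2cc(OC)cc(OC)c2)[C@H]1c1ccc(OC)cc1
F6 | step 11 | diol from 19: (Z)-2-hydroxyethylidene spiro[4.4]nonan-6-ol (carbinol epimers) | OC/C=C1/C[C@@H](c2cc(OC)cc(OC)c2)[C@H](c2ccc(OC)cc2)[C@]12C(O)C[C@H](c1cc(OC)cc(OC)c1)[C@H]2c1ccc(OC)cc1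
F7 | step 11 | (Z)-keto enal: (6-oxospiro[4.4]nonan-1-ylidene)acetaldehyde with the aryl groups of 19 | O=C/C=C1/C[C@@H](c2cc(OC)cc(OC)c2)[C@H](c2ccc(OC)cc2)[C@]12C(=O)C[C@H](c1cc(OC)cc(OC)c1)[C@H]2c1ccc(OC)cc1
F8 | step 11 | bridged ketol: 2-hydroxy analogue of 20 (C2 carbinol, epimers) | OC1C=C2C[C@@H](c3cc(OC)cc(OC)c3)[C@H](c3ccc(OC)cc3)[C@]23C(=O)[C@H]1[C@H](c1cc(OC)cc(OC)c1)[C@H]3c1ccc(OC)cc1
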